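**Retrosynthetic overview**
- The target is the bis-O-methyl ether of a 2,5-dihydroxy-3,6-bis(indol-3-yl)-1,4-benzoquinone, so the last step is a double O-methylation.
- Key disconnection: the bond between the quinone carbon and C3 of the 2-(1,1-dimethylallyl)indole. Both carbons are natively nucleophilic (enol carbon of a vinylogous acid, enamine carbon of an indole). They are joined by turning the hydroxyquinone into its phenyliodonium ylide, an enolonium equivalent.
- The mono-indolyl dihydroxyquinone comes from indole and 2,5-dihydroxy-1,4-benzoquinone by acid-catalysed conjugate addition and re-oxidation.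
- 2-(1,1-Dimethylallyl)indole comes from indole by C3 chlorination and prenyl transfer from boron to C2 with allyl inversion.
- No ring is built: both indole ring systems and the quinone ring are bought, and they are joined in the order quinone + indole, then + prenylated indole.

Assumption: the target has no stereocentre and its SMILES defines no stereo-element, so it is made as drawn and no enantioselective step is needed.

**Step 1**
Reactants: 1 1H-indole; 2 3-methylbuta-1,2-diene
Product: 5 2-(2-methylbut-3-en-2-yl)-1H-indole, via B-prenyl-9-BBN 3 (not isolated), via 3-chloro-1H-indole 4 (not isolated)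
Conditions: (a) 2, 9-BBN (0.5 M in THF), 0 °C to rt, gives 3; (b) 1, NCS, THF, 0 °C, gives 4; then Et3N, add 3 at −78 °C, warm to rt; aq. NaHCO3 work-up
Reagents that add atoms: none
Why: Reverse prenylation of the Danishefsky type, in which C3 chlorination makes C2 an imine-type electrophile (3H-indole tautomer of 4 bound to boron at nitrogen), the prenyl group passes from boron to C2 with allyl inversion through a six-membered transition state, and loss of HCl to Et3N restores the indole.

**Step 2**
Reactants: 1 1H-indole; 6 2,5-dihydroxy-1,4-benzoquinone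
Product: 8 2,5-dihydroxy-3-(1H-indol-3-yl)-1,4-benzoquinone, via 3-(indol-3-yl)benzene-1,2,4,5-tetrol 7 (not isolated)
Conditions: 6 (2.5 equiv), AcOH, 50 °C, slow addition of 1, N2; filter and wash
Reagents that add atoms: none
Why: Acid-catalysed Michael-type (Friedel–Crafts) addition of indole C3 to the free ring carbon of the protonated hydroxyquinone gives the aromatic tetrol 7, which the excess of 6 re-oxidises by redox exchange, a reported reaction type for indoles and hydroxyquinones; the excess of 6 and the lower electrophilicity of 8 hold the reaction at mono-addition.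

**Step 3 (key step)**
Reactants: 8 2,5-dihydroxy-3-(1H-indol-3-yl)-1,4-benzoquinone; 5 2-(2-methylbut-3-en-2-yl)-1H-indole
Product: 10 2,5-dihydroxy-3-(1H-indol-3-yl)-6-[2-(2-methylbut-3-en-2-yl)-1H-indol-3-yl]-1,4-benzoquinone, via phenyliodonium ylide 9 (not isolated)
Conditions: PhI(OAc)2 (1.0 equiv), CH2Cl2–MeCN, 0 °C, 1 h; evaporate cold (removes AcOH); then 5 (1.1 equiv), BF3·OEt2 (2 equiv), CH2Cl2, −20 to 0 °C; aq. work-up
Reagents that add atoms: none
Why: Proposed new method: the acidic enol carbon C6 of 8 attacks the trivalent iodine of PhI(OAc)2 to give the zwitterionic ylide 9 (known for 2-hydroxy-1,4-quinones), in which this normally nucleophilic carbon carries the hyper-leaving group PhI and so acts as an enolonium equivalent; BF3 binds the oxido oxygen to give a β-oxo alkenyl(phenyl)iodonium, C3 of 5 adds at C6 (addition–elimination, or ligand coupling at iodine), PhI leaves and tautomerisation gives 10; the closest known reaction type is the BF3·OEt2-mediated arylation of the phenyliodonium ylide of 2-hydroxy-1,4-naphthoquinone with electron-rich arenes.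

**Step 4**
Reactants: 10 2,5-dihydroxy-3-(1H-indol-3-yl)-6-[2-(2-methylbut-3-en-2-yl)-1H-indol-3-yl]-1,4-benzoquinone
Product: 11 2,5-dimethoxy-3-(1H-indol-3-yl)-6-[2-(2-methylbut-3-en-2-yl)-1H-indol-3-yl]-1,4-benzoquinone (target)
Conditions: TMSCHN2 (2 M in hexanes, 3 equiv), CH2Cl2–MeOH 4:1, 0 °C to rt
Reagents that add atoms: (trimethylsilyl)diazomethane, C[Si](C)(C)C=[N+]=[N-]
Why: Diazoalkane O-methylation of a vinylogous carboxylic acid (esterification type), in which the acidic enol OH protonates the reagent and the methyldiazonium formed methylates oxygen, while the far less acidic indole N–H and the terminal alkene do not react.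

**Compound list**
1 | 1H-indole | c1ccc2[nH]ccc2c1 | starting material
2 | 3-methylbuta-1,2-diene | C=C=C(C)C | starting material
3 | B-prenyl-9-BBN, 9-(3-methylbut-2-en-1-yl)-9-borabicyclo[3.3.1]nonane | CC(C)=CCB1C2CCCC1CCC2 | intermediate
4 | 3-chloro-1H-indole | Clc1c[nH]c2ccccc12 | intermediate
5 | 2-(2-methylbut-3-en-2-yl)-1H-indole | C=CC(C)(C)c1cc2ccccc2[nH]1 | intermediate
6 | 2,5-dihydroxy-1,4-benzoquinone | O=C1C=C(O)C(=O)C=C1O | starting material
7 | 3-(1H-indol-3-yl)benzene-1,2,4,5-tetrol | Oc1cc(O)c(O)c(-c2c[nH]c3ccccc23)c1O | intermediate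
8 | 2,5-dihydroxy-3-(1H-indol-3-yl)-1,4-benzoquinone | O=C1C=C(O)C(=O)C(c2c[nH]c3ccccc23)=C1O | intermediate
9 | phenyliodonium ylide of 8, 2-hydroxy-3-(1H-indol-3-yl)-5-oxido-6-(phenyliodonio)-1,4-benzoquinone | O=C1C(O)=C(c2c[nH]c3ccccc23)C(=O)C([O-])=C1[I+]c1ccccc1 | intermediate
10 | 2,5-dihydroxy-3-(1H-indol-3-yl)-6-[2-(2-methylbut-3-en-2-yl)-1H-indol-3-yl]-1,4-benzoquinone | C=CC(C)(C)c1[nH]c2ccccc2c1C1=C(O)C(=O)C(c2c[nH]c3ccccc23)=C(O)C1=O | intermediate
11 | 2,5-dimethoxy-3-(1H-indol-3-yl)-6-[2-(2-methylbut-3-en-2-yl)-1H-indol-3-yl]-1,4-benzoquinone | C=CC(C)(C)c1[nH]c2ccccc2c1C1=C(OC)C(=O)C(c2c[nH]c3ccccc23)=C(OC)C1=O | target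

**Step count**
Total: 4 steps. Longest linear sequence: 3 steps (1 → 5 → 10 → 11, or 6 → 8 → 10 → 11).

**Steps most likely to fail, with fallbacks**

Step 3 is the main risk. PhI(OAc)2 may oxidise the indole of 8. The ylide 9 may ring-contract, or may acylate the indole instead of arylating it. Position C3 of 5 is also hindered by the neighbouring tertiary group. The fallback sets out from 8 (with 5) and comes back at 10. It gives up the iodonium activation and uses 8 as a plain Michael acceptor. Acid-promoted conjugate addition of 5 to 8 (AcOH, or HCl in THF) gives the hydroquinone 3-(1H-indol-3-yl)-6-[2-(2-methylbut-3-en-2-yl)-1H-indol-3-yl]benzene-1,2,4,5-tetrol F1. This is oxidised in the same flask with DDQ to 10.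

Step 2 is the second risk. Indole may attack the hydroxyl-bearing carbon of 6 instead of the free ring carbon, or bis-addition may intrude. The fallback sets out from 1 and comes back at 8. Acid-promoted addition of 1 to commercial 2,5-dichloro-1,4-benzoquinone (HCl, THF) gives 2,5-dichloro-3-(1H-indol-3-yl)benzene-1,4-diol F2. DDQ oxidises this in the same flask to 2,5-dichloro-3-(1H-indol-3-yl)-1,4-benzoquinone F3. Exchange of both vinylic chlorides by addition–elimination (NaOH, MeOH–H2O, reflux, then acid) gives 8.

Step 1 is the third risk. With no C3 substituent, 4 rests as the aromatic 3-chloroindole, and allyl transfer to C2 may be slow or low-yielding. The fallback sets out from 1 and comes back at 5. It builds the quaternary carbon by cross-coupling instead. Indole is converted in one flask into lithium indole-1-carboxylate F4 (n-BuLi, then CO2). F4 is lithiated at C2 (t-BuLi) and iodinated (1,2-diiodoethane), and loses CO2 on aqueous work-up to give 2-iodo-1H-indole F5. A γ-selective Suzuki–Miyaura allyl–aryl coupling with 3-methylbut-2-enylboronic acid pinacol ester then gives 5. This uses zerovalent palladium generated from Pd(OAc)2 and a biaryl dialkylphosphine ligand chosen for branched selectivity, with K3PO4 in aqueous THF.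

**Further compounds**
F1 | step 3 | 3-(1H-indol-3-yl)-6-[2-(2-methylbut-3-en-2-yl)-1H-indol-3-yl]benzene-1,2,4,5-tetrol | C=CC(C)(C)c1[nH]c2ccccc2c1-c1c(O)c(O)c(-c2c[nH]c3ccccc23)c(O)c1O
F2 | step 2 | 2,5-dichloro-3-(1H-indol-3-yl)benzene-1,4-diol | Oc1cc(Cl)c(O)c(-c2c[nH]c3ccccc23)c1Cl
F3 | step 2 | 2,5-dichloro-3-(1H-indol-3-yl)-1,4-benzoquinone | O=C1C=C(Cl)C(=O)C(c2c[nH]c3ccccc23)=C1Cl
F4 | step 1 | lithium indole-1-carboxylate | [Li+].[O-]C(=O)n1ccc2ccccc12
F5 | step 1 | 2-iodo-1H-indole | Ic1cc2ccccc2[nH]1
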